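**Strategy.** Numbering: chroman O1 to C8a; naphthalene C1' to C8a', C1' bonded to C4 (ring C: C1'–C4'; ring D: C5'–C8'). Ring C bears only a carbon substituent at C1' and an oxygen at C4', para to each other, with C2' and C3' unsubstituted: the footprint of a 2-substituted furan fused onto a benzyne. The route therefore disconnects C1'–C8a' and C4'–C4a'. In one flask 3-methoxybenzyne adds across the furan of a benzyl-protected cis-4-furyl-2-methylchroman and acid opens the oxygen bridge, closing ring C and placing the C4' hydroxyl peri to the C5' methoxy group. The furylchroman comes from an organocatalytic Michael addition, aromatisation and ionic hydrogenation.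

Key step: step 5

Assumption: the (S,S)-diamine in step 1 is taken to give the (R) adduct, by analogy with the known sense of diamine-catalysed warfarin-type additions to benzylideneacetone; if the furyl enone responds in the opposite sense, the (R,R)-diamine is used and nothing else changes.

**Step 1**
Reactants: 1 cyclohexane-1,3-dione; 2 (E)-4-(furan-2-yl)but-3-en-2-one
Product: 5 (4R)-4-(furan-2-yl)-2-methoxy-2-methyl-2,3,4,6,7,8-hexahydro-5H-chromen-5-one (both C2 epimers), via open-chain Michael adduct 3 (not isolated), via cyclic hemiketal 4 (not isolated)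
Conditions: (S,S)-1,2-diphenylethane-1,2-diamine (10 mol %), AcOH (excess), THF, rt; then MeOH, camphorsulfonic acid (20 mol %), rt
Reagents that add atoms: methanol, CO
Why: An iminium-activated organocatalytic Michael addition of the 1,3-diketone to the enone, in which the chiral diamine shields one face of the β-carbon and so sets C4 as R, is followed by spontaneous hemiketal closure and acid-catalysed exchange with methanol to the mixed ketal, whose C2 configuration is irrelevant because that centre is reset in step 3.

**Step 2**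
Reactants: 5 (4R)-4-(furan-2-yl)-2-methoxy-2-methyl-2,3,4,6,7,8-hexahydro-5H-chromen-5-one
Product: 9 (4R)-4-(furan-2-yl)-2-methoxy-2-methyl-3,4-dihydro-2H-chromen-5-ol (both C2 epimers), via 6-phenylselanyl ketone 6 (not isolated), via selenoxide 7 (not isolated), via cross-conjugated dienone 8 (not isolated)
Conditions: LiN(iPr)2, THF, −78 °C; PhSeBr, −78 °C; then pyridine, 30% aq. H2O2, 0 °C → rt
Reagents that add atoms: none
Why: Kinetic deprotonation of the vinylogous ester at C6, selenenylation of the enolate and selenoxide syn-elimination give a cyclohexa-2,5-dienone that tautomerises to the phenol, under buffered low-temperature conditions that leave the furan, the ketal and the non-enolisable C4 centre untouched.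

**Step 3**
Reactants: 9 (4R)-4-(furan-2-yl)-2-methoxy-2-methyl-3,4-dihydro-2H-chromen-5-ol
Product: 10 (2S,4R)-4-(furan-2-yl)-2-methyl-3,4-dihydro-2H-chromen-5-ol
Conditions: Et3SiH, BF3·OEt2, CH2Cl2, −78 → −30 °C
Reagents that add atoms: none
Why: Ionic hydrogenation, in which the Lewis acid ionises the ketal to the cyclic aryl oxocarbenium ion and the silane delivers hydride to the face of C2 opposite the C4 furyl group, sets C2 as S and so gives the 2,4-cis chroman from both ketal epimers.

**Step 4**
Reactants: 10 (2S,4R)-4-(furan-2-yl)-2-methyl-3,4-dihydro-2H-chromen-5-ol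
Product: 11 (2S,4R)-5-(benzyloxy)-4-(furan-2-yl)-2-methyl-3,4-dihydro-2H-chromene
Conditions: BnBr, K2CO3, DMF, rt
Reagents that add atoms: benzyl bromide, BrCc1ccccc1
Why: Williamson etherification of the phenoxide installs a benzyl ether that should survive fluoride, the aryne, acid and the later methylation, and is removable at the end by hydrogenolysis.

**Step 5**
Reactants: 11 (2S,4R)-5-(benzyloxy)-4-(furan-2-yl)-2-methyl-3,4-dihydro-2H-chromene; 12 3-methoxy-2-(trimethylsilyl)phenyl trifluoromethanesulfonate
Product: 15 4-[(2S,4S)-5-(benzyloxy)-2-methyl-3,4-dihydro-2H-chromen-4-yl]-8-methoxynaphthalen-1-ol, via 3-methoxybenzyne 13 (not isolated), via oxygen-bridged cycloadduct 14 (not isolated)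
Conditions: 12 (2 equiv, slow addition), CsF, MeCN, rt; then 3 M HCl in MeOH, 0 °C → rt, under N2
Reagents that add atoms: none
Why: Fluoride attacks silicon of 12 and triflate leaves to give 3-methoxybenzyne 13, which adds across C2 and C5 of the furan in a concerted suprafacial (4+2) cycloaddition (aryne–furan Diels–Alder reaction), forming C1'–C8a' and C4'–C4a' together. Ring C is closed by this single intermolecular cycloaddition as a six-membered carbocycle spanned by the former furan oxygen. Acid then protonates the bridging oxygen, the tertiary, allylic and benzylic C1'–O bond ionises, and loss of the C4' proton aromatises ring C, which is the known acid isomerisation of 1,4-epoxy-1,4-dihydronaphthalenes to 1-naphthols. The two bridgehead stereocentres of 14 form without control and are erased on aromatisation, so 15 gains no stereocentre, and the chroman centres carry no enolisable or ionisable bond and should be unchanged. The step needs the distal regiochemistry, with the chromanyl-bearing bridgehead remote from the methoxy group; this rests on the steric clash between the branched chromanyl substituent and the methoxy group flanking the aryne, which must override the weak opposing polarisation of the aryne. It also needs bridge opening at C1' and not at C4', which the extra carbon substituent on C1' should favour over the methoxy-assisted alternative.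

**Step 6**
Reactants: 15 4-[(2S,4S)-5-(benzyloxy)-2-methyl-3,4-dihydro-2H-chromen-4-yl]-8-methoxynaphthalen-1-ol
Product: 16 (2S,4S)-5-(benzyloxy)-4-(4,5-dimethoxynaphthalen-1-yl)-2-methyl-3,4-dihydro-2H-chromene
Conditions: MeI, K2CO3, DMF, rt, under N2
Reagents that add atoms: iodomethane, CI
Why: Williamson O-methylation of the only free hydroxyl group, the naphthol, should proceed once carbonate in a dipolar aprotic solvent breaks its hydrogen bond to the peri methoxy group.

**Step 7**
Reactants: 16 (2S,4S)-5-(benzyloxy)-4-(4,5-dimethoxynaphthalen-1-yl)-2-methyl-3,4-dihydro-2H-chromene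
Product: 17 Cladonaphchrom B [(2S,4S)-4-(4,5-dimethoxynaphthalen-1-yl)-2-methyl-3,4-dihydro-2H-chromen-5-ol]
Conditions: H2 (1 atm), 10% Pd/C, EtOAc–MeOH, rt
Reagents that add atoms: none
Why: Catalytic hydrogenolysis of the benzyl aryl ether should leave the methyl ethers, the non-benzylic C2–O bond of the chroman and both stereocentres unchanged.

**Compound list**
1 | cyclohexane-1,3-dione | O=C1CCCC(=O)C1 | starting material
2 | (E)-4-(furan-2-yl)but-3-en-2-one (furfurylideneacetone) | CC(=O)/C=C/c1ccco1 | starting material
3 | (R)-2-[1-(furan-2-yl)-3-oxobutyl]cyclohexane-1,3-dione | o1cccc1[C@@H](C2C(=O)CCCC2=O)CC(C)=O | intermediate (not isolated)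
4 | (4R)-4-(furan-2-yl)-2-hydroxy-2-methyl-2,3,4,6,7,8-hexahydro-5H-chromen-5-one (C2 epimers) | o1cccc1[C@@H]2CC(C)(O)OC3=C2C(=O)CCC3 | intermediate (not isolated)
5 | (4R)-4-(furan-2-yl)-2-methoxy-2-methyl-2,3,4,6,7,8-hexahydro-5H-chromen-5-one (C2 epimers) | o1cccc1[C@@H]2CC(C)(OC)OC3=C2C(=O)CCC3 | intermediate
6 | (4R)-4-(furan-2-yl)-2-methoxy-2-methyl-6-(phenylselanyl)-2,3,4,6,7,8-hexahydro-5H-chromen-5-one | o1cccc1[C@@H]2CC(C)(OC)OC3=C2C(=O)C([Se]c4ccccc4)CC3 | intermediate (not isolated)
7 | (4R)-4-(furan-2-yl)-2-methoxy-2-methyl-6-(phenylseleninyl)-2,3,4,6,7,8-hexahydro-5H-chromen-5-one | o1cccc1[C@@H]2CC(C)(OC)OC3=C2C(=O)C([Se](=O)c4ccccc4)CC3 | intermediate (not isolated)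
8 | (4R)-4-(furan-2-yl)-2-methoxy-2-methyl-2,3,4,8-tetrahydro-5H-chromen-5-one | o1cccc1[C@@H]2CC(C)(OC)OC3=C2C(=O)C=CC3 | intermediate (not isolated)
9 | (4R)-4-(furan-2-yl)-2-methoxy-2-methyl-3,4-dihydro-2H-chromen-5-ol (C2 epimers) | o1cccc1[C@@H]2CC(C)(OC)Oc3cccc(O)c32 | intermediate
10 | (2S,4R)-4-(furan-2-yl)-2-methyl-3,4-dihydro-2H-chromen-5-ol (2,4-cis) | o1cccc1[C@@H]2C[C@H](C)Oc3cccc(O)c32 | intermediate
11 | (2S,4R)-5-(benzyloxy)-4-(furan-2-yl)-2-methyl-3,4-dihydro-2H-chromene (2,4-cis) | o1cccc1[C@@H]2C[C@H](C)Oc3cccc(OCc4ccccc4)c32 | intermediate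
12 | 3-methoxy-2-(trimethylsilyl)phenyl trifluoromethanesulfonate | COc1cccc(OS(=O)(=O)C(F)(F)F)c1[Si](C)(C)C | starting material
13 | 3-methoxybenzyne | COC1=CC=CC#C1 | intermediate (not isolated)
14 | (2S,4R)-5-(benzyloxy)-4-(5-methoxy-1,4-dihydro-1,4-epoxynaphthalen-1-yl)-2-methyl-3,4-dihydro-2H-chromene (both bridgehead diastereomers) | COc1cccc2c1C3C=CC2(O3)[C@@H]4C[C@H](C)Oc5cccc(OCc6ccccc6)c54 | intermediate (not isolated)
15 | 4-[(2S,4S)-5-(benzyloxy)-2-methyl-3,4-dihydro-2H-chromen-4-yl]-8-methoxynaphthalen-1-ol | COc1cccc2c([C@@H]3C[C@H](C)Oc4cccc(OCc5ccccc5)c43)ccc(O)c12 | intermediate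
16 | (2S,4S)-5-(benzyloxy)-4-(4,5-dimethoxynaphthalen-1-yl)-2-methyl-3,4-dihydro-2H-chromene | COc1cccc2c([C@@H]3C[C@H](C)Oc4cccc(OCc5ccccc5)c43)ccc(OC)c12 | intermediate
17 | Cladonaphchrom B, (2S,4S)-4-(4,5-dimethoxynaphthalen-1-yl)-2-methyl-3,4-dihydro-2H-chromen-5-ol | COc1cccc2c([C@@H]3C[C@H](C)Oc4cccc(O)c43)ccc(OC)c12 | target

**Step count:** 7 steps in total. Longest linear sequence: 7 steps (from 1 and 2; 12 is used as purchased).

**Steps most likely to fail**

1. Step 5. The aryne may add with the chromanyl-bearing furan terminus next to the methoxy group (poor regiocontrol), and on acid treatment the bridge may ionise at C4' with migration of the chromanyl group. The fallback runs from 11 back to 16 and replaces the methoxy group, for the cycloaddition only, by a pinacolboryl group, which is bulkier and polarises the aryne in the helpful sense. The aryne 3-(pinacolboryl)benzyne F1 would be generated at −78 °C in THF with iPrMgCl·LiCl from 2-iodo-3-(4,4,5,5-tetramethyl-1,3,2-dioxaborolan-2-yl)phenyl trifluoromethanesulfonate (prepared separately) in the presence of 11. This should give the distal boryl cycloadduct F2, which a mild sulfonic acid in CH2Cl2 would isomerise to the 8-boryl-1-naphthol F3. Oxidation of the C–B bond (NaBO3·4H2O, THF–H2O) would give the naphthalene-1,8-diol F4, and double methylation (MeI, K2CO3, DMF) would rejoin the route at 16.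

2. Step 3. Hydride may be delivered syn to the furyl group (poor facial selectivity, giving the 2,4-trans chroman), or the Lewis acid may degrade the furan. The fallback runs from 9 back to 10 and fixes C2 by reagent control instead of ring conformation. The ketal of 9 would be hydrolysed (1 M HCl, THF, rt) to the hemiketal F5, which equilibrates with its open-chain methyl ketone. That ketone would be reduced by an (R)-selective alcohol dehydrogenase (for example that of Lactobacillus kefir, NADP+, iPrOH, pH 7 buffer) to the (1R,3R)-hydroxybutyl resorcinol F6. Mitsunobu cyclisation (PPh3, diisopropyl azodicarboxylate, THF, 0 °C) would then close the pyran ring with inversion at the carbinol carbon, giving 10.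

3. Step 2. Deprotonation may occur at the γ-position instead of C6, or the furan may be oxidised during the peroxide stage. The fallback runs from 5 back to 9 and avoids peroxide altogether. The kinetic enolate of 5 (LiN(iPr)2, THF, −78 °C) would be trapped with Me3SiCl as the silyl dienol ether F7. Dehydrosilylation with Pd(OAc)2 (divalent palladium) in MeCN at rt (Saegusa–Ito oxidation) would then give dienone 8, which tautomerises to 9.

**Further compounds**
F1 | step 5 | 3-(4,4,5,5-tetramethyl-1,3,2-dioxaborolan-2-yl)benzyne | CC1(C)OB(OC1(C)C)C2=CC=CC#C2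
F2 | step 5 | (2S,4R)-5-(benzyloxy)-2-methyl-4-[5-(4,4,5,5-tetramethyl-1,3,2-dioxaborolan-2-yl)-1,4-dihydro-1,4-epoxynaphthalen-1-yl]-3,4-dihydro-2H-chromene | CC1(C)OB(OC1(C)C)c2cccc3c2C4C=CC3(O4)[C@@H]5C[C@H](C)Oc6cccc(OCc7ccccc7)c65
F3 | step 5 | 4-[(2S,4S)-5-(benzyloxy)-2-methyl-3,4-dihydro-2H-chromen-4-yl]-8-(4,4,5,5-tetramethyl-1,3,2-dioxaborolan-2-yl)naphthalen-1-ol | CC1(C)OB(OC1(C)C)c2cccc3c([C@@H]4C[C@H](C)Oc5cccc(OCc6ccccc6)c54)ccc(O)c23
F4 | step 5 | 4-[(2S,4S)-5-(benzyloxy)-2-methyl-3,4-dihydro-2H-chromen-4-yl]naphthalene-1,8-diol | Oc1cccc2c([C@@H]3C[C@H](C)Oc4cccc(OCc5ccccc5)c43)ccc(O)c12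
F5 | step 3 | (4R)-4-(furan-2-yl)-2-methyl-3,4-dihydro-2H-chromene-2,5-diol | o1cccc1[C@@H]2CC(C)(O)Oc3cccc(O)c32
F6 | step 3 | 2-[(1R,3R)-1-(furan-2-yl)-3-hydroxybutyl]benzene-1,3-diol | o1cccc1[C@@H](c2c(O)cccc2O)C[C@@H](C)O
F7 | step 2 | (4R)-4-(furan-2-yl)-2-methoxy-2-methyl-5-(trimethylsilyloxy)-3,4,7,8-tetrahydro-2H-chromene | o1cccc1[C@@H]2CC(C)(OC)OC3=C2C(O[Si](C)(C)C)=CCC3
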